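**Plan**

1. Numbering (lignan convention): C7/C7' are the two ArCH(OH) carbons, C8/C8' the ring CH carbons, C9/C9' the ring OCH2 carbons; Ar = 4-hydroxy-3-methoxyphenyl. The target is 7S,8R,8'R,7'R with a trans-3,4-disubstituted oxolane.
2. Retrosynthesis: remove the two phenolic benzyl groups; take C7–OH back to a C7 ketone and this to a 1,3-dithiane; cut the ring bond O–C9' (1,4-diol); raise C9/C9' to a 5-menthyloxy-γ-lactone; then cut C7'–C8' (aldol) and C7–C8 (conjugate addition) in one operation, giving two molecules of O-benzylvanillin and (5R)-5-(l-menthyloxy)furan-2(5H)-one.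
3. Enabling feature: the oxolane ring C8–C9–O–C9'–C8' is a reduced butenolide with C8 as its β-carbon, and the C7 oxygen stands 1,4 to the C9' oxygen (O–C7–C8–C8'–C9'–O). C7 therefore has to enter as an acyl anion (2-aryl-1,3-dithiane), a union of two acceptor carbons by polarity reversal.
4. Forward: the chain is joined first (three-component 1,4-addition/aldol builds the whole C6C3–C6C3 skeleton on the lactone); LiAlH4 then frees the 1,4-diol and the auxiliary; the oxolane is closed by O–C9' bond formation; C7 is unmasked and reduced; the phenols are freed.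
5. Stereochemistry: C8 from the menthyloxy acetal centre (addition anti to it); C8' trans to C8; C7' (R) from the chair aldol transition state (anti aldol); C7 (S) from an oxazaborolidine-catalysed reduction that matches the Felkin–Anh preference.
6. Helpers and their removal: dithiane (umpolung, and it keeps C7 free of oxygen during ring closure; step 5); menthyloxy acetal and lactone carbonyl (step 3); benzyl ethers (step 7).

Key step: step 2

Assumption: (5R)-5-(l-menthyloxy)furan-2(5H)-one (3) is treated as a purchasable single enantiomer, as is O-benzylvanillin (1).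

**Route**

Step 1
Reactants: 1 4-(benzyloxy)-3-methoxybenzaldehyde
Product: 2 2-[4-(benzyloxy)-3-methoxyphenyl]-1,3-dithiane
Conditions: HS(CH2)3SH, BF3·OEt2 (cat.), CH2Cl2, 0 °C → rt
Reagents that add atoms: propane-1,3-dithiol, SCCCS
Why: Lewis-acid-catalysed dithioacetalisation of an aromatic aldehyde (Corey–Seebach dithiane formation) should proceed cleanly, the aryl benzyl and methyl ethers being inert to catalytic BF3 at this temperature, and no stereocentre is involved.

Step 2
Reactants: 2 2-[4-(benzyloxy)-3-methoxyphenyl]-1,3-dithiane; 3 (5R)-5-(l-menthyloxy)furan-2(5H)-one; 1 4-(benzyloxy)-3-methoxybenzaldehyde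
Product: 7 (3S,4R,5R)-4-{2-[4-(benzyloxy)-3-methoxyphenyl]-1,3-dithian-2-yl}-3-{(R)-[4-(benzyloxy)-3-methoxyphenyl](hydroxy)methyl}-5-{[(1R,2S,5R)-5-methyl-2-(propan-2-yl)cyclohexyl]oxy}oxolan-2-one, via 2-lithio-2-[4-(benzyloxy)-3-methoxyphenyl]-1,3-dithiane 4 (not isolated), via lithium lactone enolate 5 (not isolated), via lithium aldolate 6 (not isolated)
Conditions: n-BuLi, THF, −78 → −30 °C; 3, −78 °C; 1, −78 °C; AcOH, −78 °C
Reagents that add atoms: none
Why: Corey–Seebach umpolung: deprotonation of 2 gives the charge-delocalised 2-lithio-dithiane 4, an acyl-anion equivalent for C7, which adds 1,4 to butenolide 3 at C4 (the future C8) and so forms the C7–C8 bond between two carbons that are both acceptors in their natural polarity; the lithium enolate 5 so formed is intercepted at C3 (future C8') by aldehyde 1 to give aldolate 6 and, after cold protonation, 7. The closest known reaction type is the three-component tandem conjugate addition–aldol of lithiated 2-aryl-1,3-dithianes to 5-alkoxyfuran-2(5H)-ones. No ring is closed here; the lactone is carried through intact and supplies the atoms of the later oxolane. C8 is controlled by the (5R)-menthyloxy acetal centre (future C9), the nucleophile entering anti to the alkoxy group; C8' is controlled by C8, the aldehyde approaching anti to the very large aryl-dithianyl group (3,4-trans); C7' is controlled by the closed Zimmerman–Traxler chair of the ring-fixed (E)-enolate, which should favour the anti aldol, i.e. 7'R. The step needs 1,4- over 1,2-addition (secured by the soft, aryl-stabilised dithianyl anion and the unhindered β-carbon of the cis-locked enoate), facial control (secured by the acetal substituent) and kinetic control of the aldol (aldehyde added and the aldolate protonated at −78 °C so that retro-aldol equilibration is avoided).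

Step 3
Reactants: 7 the tandem adduct (lactone)
Product: 8 (2R,3R)-2-{2-[4-(benzyloxy)-3-methoxyphenyl]-1,3-dithian-2-yl}-3-{(R)-[4-(benzyloxy)-3-methoxyphenyl](hydroxy)methyl}butane-1,4-diol
Conditions: LiAlH4, THF, 0 °C → rt; aq. NaOH work-up
Reagents that add atoms: none
Why: LiAlH4 reduction of a γ-alkoxy lactone (pseudo-ester) should open the lactone, let the hemiacetal alkoxide at C9 collapse to an aldehyde that is reduced as well, and so deliver both C9 and C9' as CH2OH with release of menthol, while the dithiane, the benzyl ethers and all stereocentres are untouched.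

Step 4
Reactants: 8 the triol
Product: 9 (R)-[4-(benzyloxy)-3-methoxyphenyl]{(3R,4R)-4-[2-(4-benzyloxy-3-methoxyphenyl)-1,3-dithian-2-yl]oxolan-3-yl}methanol
Conditions: PPh3, DIAD, THF, 0 °C → rt
Reagents that add atoms: none
Why: Mitsunobu cyclodehydration of a 1,4-diol (5-exo-tet etherification) should close only the C9–O–C9' ring, because only primary hydroxyls are activated at this temperature, activated C9' can be reached by O9 alone (O7' would give an oxetane), activated C9 is captured faster by the primary O9' than by the hindered benzylic O7', and C7 carries no oxygen while it is a dithiane; the bond forms at CH2, so no stereocentre changes.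

Step 5
Reactants: 9 the oxolane dithiane
Product: 10 [4-(benzyloxy)-3-methoxyphenyl]{(3R,4R)-4-[(R)-[4-(benzyloxy)-3-methoxyphenyl](hydroxy)methyl]oxolan-3-yl}methanone
Conditions: MeI, CaCO3, MeCN–H2O (9:1), 40 °C
Reagents that add atoms: water, O
Why: Alkylative hydrolysis of the dithioketal (S-methylation, opening to the aryl-stabilised thionium ion, capture by water) under carbonate buffer should unmask the C7 ketone without touching the benzylic alcohol or the benzyl ethers, and C8 stays trans because that is the more stable arrangement and the trans-fused hemiketal cannot form.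

Step 6
Reactants: 10 the hydroxy ketone
Product: 11 (S)-[4-(benzyloxy)-3-methoxyphenyl]{(3R,4R)-4-[(R)-[4-(benzyloxy)-3-methoxyphenyl](hydroxy)methyl]oxolan-3-yl}methanol
Conditions: Me-CBS (cat., the antipode that gives the 7S carbinol), BH3·SMe2, THF, −20 °C; MeOH
Reagents that add atoms: none
Why: Corey–Bakshi–Shibata reduction with the oxazaborolidine of the required handedness should deliver hydride to the face of the aryl ketone that gives the (S)-carbinol (aryl as the large group), and this is also the Felkin–Anh face (hydride anti to the more substituted ring carbon C8'), so catalyst and substrate control are matched for 7S.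

Step 7
Reactants: 11 the bis-benzyl ether
Product: 12 4-[(S)-hydroxy{(3R,4R)-4-[(R)-hydroxy(4-hydroxy-3-methoxyphenyl)methyl]oxolan-3-yl}methyl]-2-methoxyphenol
Conditions: H2 (1 atm), 10% Pd/C, EtOAc–MeOH, rt
Reagents that add atoms: none
Why: Hydrogenolysis of the two phenolic benzyl ethers over Pd/C under neutral conditions should be much faster than cleavage of the secondary benzylic C–OH bonds, so both carbinols and all four stereocentres are kept.

**Compound list**

1 | 4-(benzyloxy)-3-methoxybenzaldehyde (O-benzylvanillin) | COc1cc(C=O)ccc1OCc1ccccc1 | starting material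
2 | 2-[4-(benzyloxy)-3-methoxyphenyl]-1,3-dithiane | COc1cc(C2SCCCS2)ccc1OCc1ccccc1 | intermediate
3 | (5R)-5-{[(1R,2S,5R)-5-methyl-2-(propan-2-yl)cyclohexyl]oxy}furan-2(5H)-one [(5R)-5-(l-menthyloxy)-2(5H)-furanone] | O=C1C=C[C@H](O[C@@H]2C[C@H](C)CC[C@H]2C(C)C)O1 | starting material
4 | 2-lithio-2-[4-(benzyloxy)-3-methoxyphenyl]-1,3-dithiane | COc1cc(C2([Li])SCCCS2)ccc1OCc1ccccc1 | intermediate
5 | lithium enolate of the 1,4-adduct (aryl-dithianyl group at C4 anti to the menthyloxy group at C5) | COc1cc(C2(SCCCS2)[C@H]3[C@H](O[C@@H]4C[C@H](C)CC[C@H]4C(C)C)OC(O[Li])=C3)ccc1OCc1ccccc1 | intermediate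
6 | lithium aldolate of 7 | COc1cc(C2(SCCCS2)[C@H]3[C@H](O[C@@H]4C[C@H](C)CC[C@H]4C(C)C)OC(=O)[C@@H]3[C@@H](O[Li])c5ccc(OCc6ccccc6)c(OC)c5)ccc1OCc1ccccc1 | intermediate
7 | (3S,4R,5R)-4-{2-[4-(benzyloxy)-3-methoxyphenyl]-1,3-dithian-2-yl}-3-{(R)-[4-(benzyloxy)-3-methoxyphenyl](hydroxy)methyl}-5-(l-menthyloxy)oxolan-2-one | COc1cc(C2(SCCCS2)[C@H]3[C@H](O[C@@H]4C[C@H](C)CC[C@H]4C(C)C)OC(=O)[C@@H]3[C@@H](O)c5ccc(OCc6ccccc6)c(OC)c5)ccc1OCc1ccccc1 | intermediate
8 | (2R,3R)-2-{2-[4-(benzyloxy)-3-methoxyphenyl]-1,3-dithian-2-yl}-3-{(R)-[4-(benzyloxy)-3-methoxyphenyl](hydroxy)methyl}butane-1,4-diol | COc1cc(C2(SCCCS2)[C@@H](CO)[C@H](CO)[C@@H](O)c3ccc(OCc4ccccc4)c(OC)c3)ccc1OCc1ccccc1 | intermediate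
9 | (R)-[4-(benzyloxy)-3-methoxyphenyl]{(3R,4R)-4-[2-(4-benzyloxy-3-methoxyphenyl)-1,3-dithian-2-yl]oxolan-3-yl}methanol | COc1cc(C2(SCCCS2)[C@H]3COC[C@@H]3[C@@H](O)c4ccc(OCc5ccccc5)c(OC)c4)ccc1OCc1ccccc1 | intermediate
10 | [4-(benzyloxy)-3-methoxyphenyl]{(3R,4R)-4-[(R)-[4-(benzyloxy)-3-methoxyphenyl](hydroxy)methyl]oxolan-3-yl}methanone | COc1cc(C(=O)[C@H]2COC[C@@H]2[C@@H](O)c3ccc(OCc4ccccc4)c(OC)c3)ccc1OCc1ccccc1 | intermediate
11 | (S)-[4-(benzyloxy)-3-methoxyphenyl]{(3R,4R)-4-[(R)-[4-(benzyloxy)-3-methoxyphenyl](hydroxy)methyl]oxolan-3-yl}methanol | COc1cc([C@@H](O)[C@H]2COC[C@@H]2[C@@H](O)c3ccc(OCc4ccccc4)c(OC)c3)ccc1OCc1ccccc1 | intermediate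
12 | 4-[(S)-hydroxy{(3R,4R)-4-[(R)-hydroxy(4-hydroxy-3-methoxyphenyl)methyl]oxolan-3-yl}methyl]-2-methoxyphenol | COc1cc([C@@H](O)[C@H]2COC[C@@H]2[C@@H](O)c2ccc(O)c(OC)c2)ccc1O | target

**Summary**

Total step count: 7. Longest linear sequence: 7 steps (1 → 12; compound 1 is used in steps 1 and 2).

Steps most likely to fail:

Step 2. The aldol half of the tandem reaction may discriminate poorly between the competing cyclic transition states, or the aldolate may equilibrate by retro-aldol reaction, so that the C7' carbinol forms mainly with the wrong (S, syn) configuration. The fallback corrects C7' by SN2 inversion after ring closure instead of demanding it from the C–C bond formation. It sets out from the unchanged step-2 reaction of 2, 3 and 1 and comes back at 9. The syn-aldol lactone (C7'-epimer of 7) F1 is reduced with LiAlH4 to the epimeric triol F2. This is closed under the step-4 conditions to the epimeric oxolane carbinol F3. Its only hydroxyl is inverted by Mitsunobu esterification (4-nitrobenzoic acid, PPh3, DIAD, THF) to the (R)-configured 4-nitrobenzoate F4, and K2CO3 in MeOH then gives 9.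

Step 4. Ring closure may take the wrong course: through the benzylic oxygen O7' (7',9-ether), through activation of the benzylic alcohol, or through capture of the activated carbon by a dithiane sulfur. The fallback replaces the direct dehydration by a protecting-group-controlled, base-mediated Williamson closure in which the alkoxide is formed before the leaving group. It sets out from 7 and comes back at 9. Silylation (TBSOTf, 2,6-lutidine, CH2Cl2) gives the silyl ether of the lactone F5, and LiAlH4 gives the protected 1,4-diol F6. n-BuLi followed by one equivalent of TsCl gives the mono-tosylate F7 (drawn at the C9' oxygen; the C9 isomer closes to the same ring), which on a second equivalent of base closes to the silyl-protected oxolane F8. TBAF then gives 9.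

Step 6. Hydride delivery to the C7 ketone may show poor facial selectivity (uncatalysed reduction, or internal delivery from the borate formed at O7'), and the C8 centre may be lost by enolisation toward the cis-fused hemiketal. The fallback uses substrate control on a protected ketone instead of catalyst control. It sets out from 10 and comes back at 11. Silylation (TIPSOTf, 2,6-lutidine, CH2Cl2, −78 °C) gives the silyl ether of the ketone F9. L-Selectride (THF, −78 °C) should then attack anti to the now very large C8' arm (Felkin–Anh) to give the (S)-carbinol silyl ether F10, and TBAF gives 11.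

Further compounds
F1 | step 2 | C7'-epimer of 7 (syn-aldol lactone with (S)-carbinol) | COc1cc(C2(SCCCS2)[C@H]3[C@H](O[C@@H]4C[C@H](C)CC[C@H]4C(C)C)OC(=O)[C@@H]3[C@H](O)c5ccc(OCc6ccccc6)c(OC)c5)ccc1OCc1ccccc1
F2 | step 2 | C7'-epimer of triol 8 | COc1cc(C2(SCCCS2)[C@@H](CO)[C@H](CO)[C@H](O)c3ccc(OCc4ccccc4)c(OC)c3)ccc1OCc1ccccc1
F3 | step 2 | C7'-epimer of oxolane carbinol 9 | COc1cc(C2(SCCCS2)[C@H]3COC[C@@H]3[C@H](O)c4ccc(OCc5ccccc5)c(OC)c4)ccc1OCc1ccccc1
F4 | step 2 | 4-nitrobenzoate ester of 9 ((R) at C7') | COc1cc(C2(SCCCS2)[C@H]3COC[C@@H]3[C@@H](OC(=O)c6ccc(cc6)[N+](=O)[O-])c4ccc(OCc5ccccc5)c(OC)c4)ccc1OCc1ccccc1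
F5 | step 4 | O-tert-butyldimethylsilyl ether of 7 | COc1cc(C2(SCCCS2)[C@H]3[C@H](O[C@@H]4C[C@H](C)CC[C@H]4C(C)C)OC(=O)[C@@H]3[C@@H](O[Si](C)(C)C(C)(C)C)c5ccc(OCc6ccccc6)c(OC)c5)ccc1OCc1ccccc1
F6 | step 4 | O7'-tert-butyldimethylsilyl ether of triol 8 (1,4-diol) | COc1cc(C2(SCCCS2)[C@@H](CO)[C@H](CO)[C@@H](O[Si](C)(C)C(C)(C)C)c3ccc(OCc4ccccc4)c(OC)c3)ccc1OCc1ccccc1
F7 | step 4 | mono-tosylate of F6 (at the C9' oxygen) | COc1cc(C2(SCCCS2)[C@@H](CO)[C@H](COS(=O)(=O)c5ccc(C)cc5)[C@@H](O[Si](C)(C)C(C)(C)C)c3ccc(OCc4ccccc4)c(OC)c3)ccc1OCc1ccccc1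
F8 | step 4 | O-tert-butyldimethylsilyl ether of 9 | COc1cc(C2(SCCCS2)[C@H]3COC[C@@H]3[C@@H](O[Si](C)(C)C(C)(C)C)c4ccc(OCc5ccccc5)c(OC)c4)ccc1OCc1ccccc1
F9 | step 6 | O-triisopropylsilyl ether of ketone 10 | COc1cc(C(=O)[C@H]2COC[C@@H]2[C@@H](O[Si](C(C)C)(C(C)C)C(C)C)c3ccc(OCc4ccccc4)c(OC)c3)ccc1OCc1ccccc1
F10 | step 6 | O7'-triisopropylsilyl ether of 11 | COc1cc([C@@H](O)[C@H]2COC[C@@H]2[C@@H](O[Si](C(C)C)(C(C)C)C(C)C)c3ccc(OCc4ccccc4)c(OC)c3)ccc1OCc1ccccc1
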